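**Plan**

1. Cuts: CO2H back to CO2Me; then a retro-[4+2] across C4–C5 and C3a–C7a of the tetrahydro-1H-indene core, which opens the cyclohexene and the cyclopentene together to an acyclic hexaenoate; then the side-chain bond C2′–C3′ (C12–C13 of the chain) to a trienyl iodide and (E)-styrylboronic acid; then C2=C3, C4=C5 and the C11–C12 terminus back to methyl (R)-3-hydroxy-2-methylpropanoate.
2. Forward: the ester arm of this building block is grown into the (E,E,E)-trienyl iodide (two Wittig homologations, Corey–Fuchs alkyne, hydrozirconation–iodination). The alcohol arm is then grown into the (2E,4Z)-dienoate (oxidation, Still–Gennari, reduction, oxidation–Wittig).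
3. Key event: Suzuki–Miyaura coupling completes the chain; the hexaenoate is heated in the same flask and closes the cyclohexene and the cyclopentene in one intramolecular Diels–Alder reaction.
4. Enabling feature: the bond made is the central sp2–sp2 single bond of the side-chain diene (both carbons alkenyl, coupled with retention). The cyclohexene C3a–C4–C5–C6=C7–C7a, fused to the cyclopentene at C3a–C7a, is a Diels–Alder retron whose three-atom tether is C3=C2–C1.
5. Stereochemistry: C1 comes from the chiral-pool ester; C3a, C4, C5 and C7a arise together in the cycloaddition (ester-endo, tether-exo transition state, diene face fixed by allylic 1,3-strain at C1). Alkene geometries come from Wittig (E), Still–Gennari (Z), syn-hydrozirconation (E) and stereoretentive coupling.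

Key step: step 13

Remark: it is assumed that the [4+2] closure of the ester-activated polyenes 23 and 25 is slow at 25 °C, so that 23 can be prepared and coupled before it cyclises. Linear compounds are numbered from the carbonyl or carbinol carbon, bicyclic ones as 1H-indenes.

**Route**

Step 1
Reactants: 1 methyl (R)-3-hydroxy-2-methylpropanoate; 2 tert-butyldimethylsilyl chloride
Product: 3 methyl (R)-3-[(tert-butyldimethylsilyl)oxy]-2-methylpropanoate
Conditions: TBSCl, imidazole, DMF, 0 to 25 °C
Reagents that add atoms: tert-butyldimethylsilyl chloride (2), CC(C)(C)[Si](C)(C)Cl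
Why: Silylation of the primary alcohol with a silyl chloride and imidazole is chemoselective and leaves the stereocentre untouched.

Step 2
Reactants: 3 methyl (R)-3-[(tert-butyldimethylsilyl)oxy]-2-methylpropanoate
Product: 4 (R)-3-[(tert-butyldimethylsilyl)oxy]-2-methylpropanal
Conditions: i-Bu2AlH (1.1 equiv), CH2Cl2, −78 °C; aq. potassium sodium tartrate
Reagents that add atoms: none
Why: In this partial ester reduction the aluminium hemiacetal formed by one hydride transfer is stable at −78 °C and releases the aldehyde only on work-up, without epimerisation.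

Step 3
Reactants: 4 (R)-3-[(tert-butyldimethylsilyl)oxy]-2-methylpropanal; 5 2-(triphenylphosphoranylidene)propanal
Product: 6 (2E,4S)-5-[(tert-butyldimethylsilyl)oxy]-2,4-dimethylpent-2-enal
Conditions: 5 (1.2 equiv), toluene, 90 °C
Reagents that add atoms: 2-(triphenylphosphoranylidene)propanal (5), CC(C=O)=P(c1ccccc1)(c1ccccc1)c1ccccc1
Why: The Wittig reaction of the stabilised formyl ylide is E-selective for the trisubstituted enal and, being neutral, should leave the α-stereocentre intact.

Step 4
Reactants: 6 (2E,4S)-5-[(tert-butyldimethylsilyl)oxy]-2,4-dimethylpent-2-enal; 5 2-(triphenylphosphoranylidene)propanal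
Product: 7 (2E,4E,6S)-7-[(tert-butyldimethylsilyl)oxy]-2,4,6-trimethylhepta-2,4-dienal
Conditions: 5 (1.5 equiv), toluene, 110 °C
Reagents that add atoms: 2-(triphenylphosphoranylidene)propanal (5), CC(C=O)=P(c1ccccc1)(c1ccccc1)c1ccccc1
Why: A second Wittig homologation with the same stabilised ylide on the enal should give the (2E,4E)-dienal, again with E selectivity.

Step 5
Reactants: 7 (2E,4E,6S)-7-[(tert-butyldimethylsilyl)oxy]-2,4,6-trimethylhepta-2,4-dienal; 8 carbon tetrabromide
Product: 9 tert-butyl{[(2S,3E,5E)-8,8-dibromo-2,4,6-trimethylocta-3,5,7-trien-1-yl]oxy}dimethylsilane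
Conditions: CBr4, PPh3, Zn, CH2Cl2, 0 to 25 °C; then 7, 0 °C
Reagents that add atoms: carbon tetrabromide (8), BrC(Br)(Br)Br
Why: Corey–Fuchs dibromo-olefination with the ylide made from CBr4, PPh3 and Zn converts the aldehyde into the 1,1-dibromoalkene under neutral conditions that spare the silyl ether and the diene.

Step 6
Reactants: 9 tert-butyl{[(2S,3E,5E)-8,8-dibromo-2,4,6-trimethylocta-3,5,7-trien-1-yl]oxy}dimethylsilane; 10 iodomethane
Product: 12 tert-butyldimethyl{[(2S,3E,5E)-2,4,6-trimethylnona-3,5-dien-7-yn-1-yl]oxy}silane, via lithium acetylide 11 (not isolated)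
Conditions: n-BuLi (2.2 equiv), THF, −78 °C; then MeI, −78 to 0 °C
Reagents that add atoms: iodomethane (10), CI
Why: In the second stage of the Corey–Fuchs sequence, bromine–lithium exchange, α-elimination with 1,2-shift (Fritsch–Buttenberg–Wiechell) and deprotonation give the lithium acetylide, which iodomethane methylates on carbon.

Step 7
Reactants: 12 tert-butyldimethyl{[(2S,3E,5E)-2,4,6-trimethylnona-3,5-dien-7-yn-1-yl]oxy}silane; 13 iodine
Product: 15 tert-butyl{[(2S,3E,5E,7E)-8-iodo-2,4,6-trimethylnona-3,5,7-trien-1-yl]oxy}dimethylsilane, via alkenylzirconocene chloride 14 (not isolated)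
Conditions: Cp2Zr(H)Cl (2.2 equiv), THF, 25 to 50 °C; then I2, THF, 0 °C, dark
Reagents that add atoms: iodine (13), II
Why: syn-Hydrozirconation with excess Cp2Zr(H)Cl under equilibrating conditions places zirconium on the less hindered, methyl-bearing alkyne carbon, and iodinolysis of the C–Zr bond with retention gives the E alkenyl iodide.

Step 8
Reactants: 15 tert-butyl{[(2S,3E,5E,7E)-8-iodo-2,4,6-trimethylnona-3,5,7-trien-1-yl]oxy}dimethylsilane
Product: 16 (2S,3E,5E,7E)-8-iodo-2,4,6-trimethylnona-3,5,7-trien-1-ol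
Conditions: Bu4NF, THF, 0 °C
Reagents that add atoms: none
Why: In this desilylation fluoride cleaves the Si–O bond selectively, while the alkenyl iodide and the triene are inert.

Step 9
Reactants: 16 (2S,3E,5E,7E)-8-iodo-2,4,6-trimethylnona-3,5,7-trien-1-ol
Product: 17 (2S,3E,5E,7E)-8-iodo-2,4,6-trimethylnona-3,5,7-trienal
Conditions: Dess–Martin periodinane, NaHCO3, CH2Cl2, 0 °C; used crude at once
Reagents that add atoms: none
Why: Dess–Martin oxidation buffered with NaHCO3 is fast and near-neutral, which should limit enolisation of the α-methyl β,γ-unsaturated aldehyde.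

Step 10
Reactants: 17 (2S,3E,5E,7E)-8-iodo-2,4,6-trimethylnona-3,5,7-trienal; 18 ethyl 2-[bis(2,2,2-trifluoroethoxy)phosphoryl]propanoate
Product: 19 ethyl (2Z,4S,5E,7E,9E)-10-iodo-2,4,6,8-tetramethylundeca-2,5,7,9-tetraenoate
Conditions: 18, KN(SiMe3)2, 18-crown-6, THF, −78 °C; then 17, −78 °C
Reagents that add atoms: ethyl 2-[bis(2,2,2-trifluoroethoxy)phosphoryl]propanoate (18), CCOC(=O)C(C)P(=O)(OCC(F)(F)F)OCC(F)(F)F
Why: In the Still–Gennari olefination the trifluoroethyl phosphonate anion with a crown-complexed potassium counter-ion adds and eliminates irreversibly at −78 °C to give the Z trisubstituted enoate, and the weakly basic stabilised anion should not enolise the aldehyde.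

Step 11
Reactants: 19 ethyl (2Z,4S,5E,7E,9E)-10-iodo-2,4,6,8-tetramethylundeca-2,5,7,9-tetraenoate
Product: 20 (2Z,4S,5E,7E,9E)-10-iodo-2,4,6,8-tetramethylundeca-2,5,7,9-tetraen-1-ol
Conditions: i-Bu2AlH (2.5 equiv), CH2Cl2, −78 °C
Reagents that add atoms: none
Why: i-Bu2AlH reduces the conjugated ester by 1,2-addition to the allylic alcohol without touching the alkenyl iodide or the alkene geometry.

Step 12
Reactants: 20 (2Z,4S,5E,7E,9E)-10-iodo-2,4,6,8-tetramethylundeca-2,5,7,9-tetraen-1-ol; 21 methyl 2-(triphenylphosphoranylidene)propanoate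
Product: 23 methyl (2E,4Z,6S,7E,9E,11E)-12-iodo-2,4,6,8,10-pentamethyltrideca-2,4,7,9,11-pentaenoate, via Z-enal 22 (not isolated)
Conditions: MnO2 (excess), 21 (1.5 equiv), CH2Cl2, 25 °C, dark
Reagents that add atoms: methyl 2-(triphenylphosphoranylidene)propanoate (21), COC(=O)C(C)=P(c1ccccc1)(c1ccccc1)c1ccccc1
Why: In this tandem allylic oxidation–Wittig reaction MnO2 forms the Z enal, which the stabilised ylide traps at once with E selectivity, before the enal can isomerise from Z to E.

Step 13
Reactants: 23 methyl (2E,4Z,6S,7E,9E,11E)-12-iodo-2,4,6,8,10-pentamethyltrideca-2,4,7,9,11-pentaenoate; 24 (E)-styrylboronic acid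
Product: 26 methyl (1R,3aR,4R,5S,7aS)-1,3,4,5,7-pentamethyl-5-[(1E,3E)-2-methyl-4-phenylbuta-1,3-dien-1-yl]-3a,4,5,7a-tetrahydro-1H-indene-4-carboxylate, via hexaene ester 25 (not isolated)
Conditions: 24 (1.5 equiv), Pd(OAc)2 (5 mol %), SPhos (10 mol %), K3PO4, toluene/H2O, 25 °C; then aqueous phase removed, BHT, toluene, 100 °C
Reagents that add atoms: (E)-styrylboronic acid (24), OB(O)/C=C/c1ccccc1
Why: Zerovalent palladium inserts into the C12–I bond of 23, the styryl group is transferred from the boronate, and reductive elimination joins C12 to C13 with retention at both alkenes (Suzuki–Miyaura coupling of an alkenyl iodide with an alkenylboronic acid) to give hexaene 25; on heating, the C7=C8–C9=C10 diene and the C2=C3 dienophile of 25 combine in a concerted suprafacial [4+2] cycloaddition, the closest known type being the cross-coupling/intramolecular Diels–Alder cascades of polyenes with a three-atom tether. The cyclohexene closes as the cycloaddition ring through the new bonds C2–C10 and C3–C7, and the cyclopentene closes at the same time as the tether ring (C3–C4=C5–C6–C7) when C3–C7 forms. The quaternary centres C4 and C5 of 26 follow from the E geometry of the dienophile and of the C9=C10 alkene, both kept in the suprafacial addition, and the trans ring fusion at C3a/C7a follows from the transition state in which the ester lies under the diene and the tether is exo. The face of the diene is chosen by the C6 stereocentre, whose hydrogen eclipses the C7=C8 bond to avoid allylic 1,3-strain with the C8 methyl group, so that the tether reaches the diene from one face and the C6 methyl group points to the other. The step needs the alkenyl iodide to couple before cycloaddition (coupling is run at 25 °C), periselectivity for the C7–C10 diene over the C9–C12 diene (a five-membered against a seven-membered tether ring) and endo selectivity (expected from the ester-endo preference of an E dienophile).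

Step 14
Reactants: 26 methyl (1R,3aR,4R,5S,7aS)-1,3,4,5,7-pentamethyl-5-[(1E,3E)-2-methyl-4-phenylbuta-1,3-dien-1-yl]-3a,4,5,7a-tetrahydro-1H-indene-4-carboxylate
Product: 27 (1R,3aR,4R,5S,7aS)-1,3,4,5,7-pentamethyl-5-[(1E,3E)-2-methyl-4-phenylbuta-1,3-dien-1-yl]-3a,4,5,7a-tetrahydro-1H-indene-4-carboxylic acid (27-nor-zyggomphic acid B)
Conditions: NaSEt, DMF, 60 °C; then 1 M HCl
Reagents that add atoms: none
Why: In this SN2 ester dealkylation the thiolate attacks the ester methyl group (alkyl–oxygen cleavage), which bypasses the carbonyl group shielded by two adjacent quaternary carbons and cannot epimerise any centre.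

**Compound list**

1 | methyl (R)-3-hydroxy-2-methylpropanoate | COC(=O)[C@H](C)CO | starting material
2 | tert-butyldimethylsilyl chloride | CC(C)(C)[Si](C)(C)Cl | starting material
3 | methyl (R)-3-[(tert-butyldimethylsilyl)oxy]-2-methylpropanoate | CC(C)(C)[Si](C)(C)OC[C@@H](C)C(=O)OC | intermediate
4 | (R)-3-[(tert-butyldimethylsilyl)oxy]-2-methylpropanal | CC(C)(C)[Si](C)(C)OC[C@@H](C)C=O | intermediate
5 | 2-(triphenylphosphoranylidene)propanal | CC(C=O)=P(c1ccccc1)(c1ccccc1)c1ccccc1 | starting material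
6 | (2E,4S)-5-[(tert-butyldimethylsilyl)oxy]-2,4-dimethylpent-2-enal | CC(C)(C)[Si](C)(C)OC[C@@H](C)/C=C(C)/C=O | intermediate
7 | (2E,4E,6S)-7-[(tert-butyldimethylsilyl)oxy]-2,4,6-trimethylhepta-2,4-dienal | CC(C)(C)[Si](C)(C)OC[C@@H](C)/C=C(C)/C=C(C)/C=O | intermediate
8 | carbon tetrabromide | BrC(Br)(Br)Br | starting material
9 | tert-butyl{[(2S,3E,5E)-8,8-dibromo-2,4,6-trimethylocta-3,5,7-trien-1-yl]oxy}dimethylsilane | CC(C)(C)[Si](C)(C)OC[C@@H](C)/C=C(C)/C=C(C)/C=C(Br)Br | intermediate
10 | iodomethane | CI | starting material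
11 | {(3E,5E,7S)-8-[(tert-butyldimethylsilyl)oxy]-3,5,7-trimethylocta-3,5-dien-1-yn-1-yl}lithium (lithium acetylide) | CC(C)(C)[Si](C)(C)OC[C@@H](C)/C=C(C)/C=C(C)/C#C[Li] | intermediate
12 | tert-butyldimethyl{[(2S,3E,5E)-2,4,6-trimethylnona-3,5-dien-7-yn-1-yl]oxy}silane | CC(C)(C)[Si](C)(C)OC[C@@H](C)/C=C(C)/C=C(C)/C#CC | intermediate
13 | iodine | II | starting material
14 | chlorobis(cyclopentadienyl)[(2E,4E,6E,8S)-9-[(tert-butyldimethylsilyl)oxy]-4,6,8-trimethylnona-2,4,6-trien-2-yl]zirconium (alkenylzirconocene chloride) | CC(C)(C)[Si](C)(C)OC[C@@H](C)/C=C(C)/C=C(C)/C=C(C)/[Zr](Cl)(C1C=CC=C1)C1C=CC=C1 | intermediate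
15 | tert-butyl{[(2S,3E,5E,7E)-8-iodo-2,4,6-trimethylnona-3,5,7-trien-1-yl]oxy}dimethylsilane | CC(C)(C)[Si](C)(C)OC[C@@H](C)/C=C(C)/C=C(C)/C=C(C)/I | intermediate
16 | (2S,3E,5E,7E)-8-iodo-2,4,6-trimethylnona-3,5,7-trien-1-ol | OC[C@@H](C)/C=C(C)/C=C(C)/C=C(C)/I | intermediate
17 | (2S,3E,5E,7E)-8-iodo-2,4,6-trimethylnona-3,5,7-trienal | O=C[C@@H](C)/C=C(C)/C=C(C)/C=C(C)/I | intermediate
18 | ethyl 2-[bis(2,2,2-trifluoroethoxy)phosphoryl]propanoate | CCOC(=O)C(C)P(=O)(OCC(F)(F)F)OCC(F)(F)F | starting material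
19 | ethyl (2Z,4S,5E,7E,9E)-10-iodo-2,4,6,8-tetramethylundeca-2,5,7,9-tetraenoate | CCOC(=O)/C(C)=C\[C@@H](C)/C=C(C)/C=C(C)/C=C(C)/I | intermediate
20 | (2Z,4S,5E,7E,9E)-10-iodo-2,4,6,8-tetramethylundeca-2,5,7,9-tetraen-1-ol | OC/C(C)=C\[C@@H](C)/C=C(C)/C=C(C)/C=C(C)/I | intermediate
21 | methyl 2-(triphenylphosphoranylidene)propanoate | COC(=O)C(C)=P(c1ccccc1)(c1ccccc1)c1ccccc1 | starting material
22 | (2Z,4S,5E,7E,9E)-10-iodo-2,4,6,8-tetramethylundeca-2,5,7,9-tetraenal (Z-enal) | O=C/C(C)=C\[C@@H](C)/C=C(C)/C=C(C)/C=C(C)/I | intermediate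
23 | methyl (2E,4Z,6S,7E,9E,11E)-12-iodo-2,4,6,8,10-pentamethyltrideca-2,4,7,9,11-pentaenoate | COC(=O)/C(C)=C/C(C)=C\[C@@H](C)/C=C(C)/C=C(C)/C=C(C)/I | intermediate
24 | (E)-styrylboronic acid | OB(O)/C=C/c1ccccc1 | starting material
25 | methyl (2E,4Z,6S,7E,9E,11E,13E)-2,4,6,8,10,12-hexamethyl-14-phenyltetradeca-2,4,7,9,11,13-hexaenoate (hexaene ester) | COC(=O)/C(C)=C/C(C)=C\[C@@H](C)/C=C(C)/C=C(C)/C=C(C)/C=C/c1ccccc1 | intermediate
26 | methyl (1R,3aR,4R,5S,7aS)-1,3,4,5,7-pentamethyl-5-[(1E,3E)-2-methyl-4-phenylbuta-1,3-dien-1-yl]-3a,4,5,7a-tetrahydro-1H-indene-4-carboxylate | CC1=C[C@](C)(/C=C(C)/C=C/c2ccccc2)[C@](C)(C(=O)OC)[C@H]2C(C)=C[C@@H](C)[C@H]12 | intermediate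
27 | (1R,3aR,4R,5S,7aS)-1,3,4,5,7-pentamethyl-5-[(1E,3E)-2-methyl-4-phenylbuta-1,3-dien-1-yl]-3a,4,5,7a-tetrahydro-1H-indene-4-carboxylic acid (27-nor-zyggomphic acid B) | CC1=C[C@](C)(/C=C(C)/C=C/c2ccccc2)[C@](C)(C(=O)O)[C@H]2C(C)=C[C@@H](C)[C@H]12 | target

**Step count and risks**

Total step count: 14. Longest linear sequence: 14 steps (1 to 27).

Steps most likely to fail:

Step 13. The thermal cycloaddition of the ester-activated dienophile may be too slow at 100 °C, so that E/Z isomerisation or a suprafacial [1,5]-hydrogen shift from C6 of the (4Z)-dienoate competes. It may also pass in part through the ester-exo transition state and give the cis-fused diastereomer. The fallback sets out from 23 and comes back at 27. It raises the dienophile to the aldehyde level and cyclises before coupling. Compound 23 is reduced with i-Bu2AlH to (2E,4Z,6S,7E,9E,11E)-12-iodo-2,4,6,8,10-pentamethyltrideca-2,4,7,9,11-pentaen-1-ol F1, which MnO2 oxidises to the corresponding pentaenal F2. The enal is a stronger and more endo-directing dienophile and should close on gentle warming, or with Me2AlCl at low temperature, to the bicyclic iodo aldehyde F3. Suzuki–Miyaura coupling of F3 with 24 should give the bicyclic dienyl aldehyde F4. Pinnick oxidation (NaClO2, NaH2PO4, 2-methylbut-2-ene, t-BuOH/H2O) then gives 27 and makes the ester cleavage unnecessary.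

Step 10. Enolisation of the α-methyl β,γ-unsaturated aldehyde 17 during oxidation or olefination would erode the configuration of the only pre-set stereocentre or move the C3=C4 alkene into conjugation. The fallback sets out from 16 and comes back at 20. It never places a carbonyl group next to the stereocentre. Compound 16 is converted with I2, PPh3 and imidazole into (2E,4E,6E,8S)-2,9-diiodo-4,6,8-trimethylnona-2,4,6-triene F5. Heating F5 with PPh3 in MeCN gives the phosphonium iodide F6, and NaN(SiMe3)2 at −78 °C gives the ylide F7. Wittig reaction of this non-stabilised ylide with 1-[(tert-butyldimethylsilyl)oxy]propan-2-one, a ketone class that gives Z trisubstituted allylic ethers, should give the Z allylic silyl ether F8. Desilylation with Bu4NF gives 20.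

Step 7. Regiocontrol in the addition of Zr–H across the internal alkyne of 12 may be incomplete, or the excess hydride may attack the conjugated diene. The fallback sets out from 12 and comes back at 15. It replaces steric control by electronic control. Copper-catalysed borylcupration–protonation (CuCl, Xantphos, NaOt-Bu, B2pin2, MeOH, THF) adds copper next to the conjugating diene and boron to the methyl-bearing carbon in a syn fashion and should give the trienylboronate F9. Treatment with NaOH and then I2 replaces boron by iodine with retention and gives 15.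

Further compounds
F1 | step 13 | (2E,4Z,6S,7E,9E,11E)-12-iodo-2,4,6,8,10-pentamethyltrideca-2,4,7,9,11-pentaen-1-ol | OC/C(C)=C/C(C)=C\[C@@H](C)/C=C(C)/C=C(C)/C=C(C)/I
F2 | step 13 | (2E,4Z,6S,7E,9E,11E)-12-iodo-2,4,6,8,10-pentamethyltrideca-2,4,7,9,11-pentaenal | O=C/C(C)=C/C(C)=C\[C@@H](C)/C=C(C)/C=C(C)/C=C(C)/I
F3 | step 13 | (1R,3aR,4R,5R,7aS)-5-[(1E)-2-iodoprop-1-en-1-yl]-1,3,4,5,7-pentamethyl-3a,4,5,7a-tetrahydro-1H-indene-4-carbaldehyde | CC1=C[C@](C)(/C=C(C)/I)[C@](C)(C=O)[C@H]2C(C)=C[C@@H](C)[C@H]12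
F4 | step 13 | (1R,3aR,4R,5S,7aS)-1,3,4,5,7-pentamethyl-5-[(1E,3E)-2-methyl-4-phenylbuta-1,3-dien-1-yl]-3a,4,5,7a-tetrahydro-1H-indene-4-carbaldehyde | CC1=C[C@](C)(/C=C(C)/C=C/c2ccccc2)[C@](C)(C=O)[C@H]2C(C)=C[C@@H](C)[C@H]12
F5 | step 10 | (2E,4E,6E,8S)-2,9-diiodo-4,6,8-trimethylnona-2,4,6-triene | IC[C@@H](C)/C=C(C)/C=C(C)/C=C(C)/I
F6 | step 10 | [(2S,3E,5E,7E)-8-iodo-2,4,6-trimethylnona-3,5,7-trien-1-yl]triphenylphosphonium iodide | c1ccccc1[P+](c1ccccc1)(c1ccccc1)C[C@@H](C)/C=C(C)/C=C(C)/C=C(C)/I.[I-]
F7 | step 10 | [(2S,3E,5E,7E)-8-iodo-2,4,6-trimethylnona-3,5,7-trien-1-ylidene]triphenylphosphorane | c1ccccc1P(c1ccccc1)(c1ccccc1)=C[C@@H](C)/C=C(C)/C=C(C)/C=C(C)/I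
F8 | step 10 | tert-butyl{[(2Z,4S,5E,7E,9E)-10-iodo-2,4,6,8-tetramethylundeca-2,5,7,9-tetraen-1-yl]oxy}dimethylsilane | CC(C)(C)[Si](C)(C)OC/C(C)=C\[C@@H](C)/C=C(C)/C=C(C)/C=C(C)/I
F9 | step 7 | 2-[(2Z,4E,6E,8S)-9-[(tert-butyldimethylsilyl)oxy]-4,6,8-trimethylnona-2,4,6-trien-2-yl]-4,4,5,5-tetramethyl-1,3,2-dioxaborolane | CC(C)(C)[Si](C)(C)OC[C@@H](C)/C=C(C)/C=C(C)/C=C(C)/B1OC(C)(C)C(C)(C)O1
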